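The chromanone is disconnected at two adjacent bonds of benzene ring A, C8a–O1 and C4a–C4. Because the ring oxygen and the C4 ketone sit on neighbouring carbons (C8a, C4a) and C4–C3–C2–O form a 3-oxy-2-methylbutanoyl chain, an aryne spanning C4a–C8a can insert into the C–O bond of a syn-aldol acid. That single operation attaches the whole chiral chain, frees O1 alone (O5 and O7 stay as MOM ethers) and fixes the substitution pattern. The aryne precursor is an ortho-silylaryl triflate from phloroglucinol, carrying the prenyl group between two MOM ethers. Mitsunobu closure, MOM removal and a carbene-catalysed annulation across O7/C8 complete the target.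

Key step: step 10

Assumption: the sense of induction of the triazolium catalyst in step 14 is to be confirmed in a small trial; both antipodes are commercial and the one that gives the 10R lactone is used (written below as the (5aS,10bR) salt).

Step 1
Reactants: 1 phloroglucinol
Product: 2 3,5-bis(methoxymethoxy)phenol
Conditions: MOMCl (2.0 equiv), i-Pr2NEt, CH2Cl2–DMF, 0 °C → rt
Reagents that add atoms: chloromethyl methyl ether, COCCl
Why: Williamson-type O-alkylation of the symmetric triol is statistical, so two equivalents should favour the bis-ether, which is separated from the mono- and tris-ethers by chromatography.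

Step 2
Reactants: 2 3,5-bis(methoxymethoxy)phenol
Product: 3 [3,5-bis(methoxymethoxy)phenoxy]triisopropylsilane
Conditions: TIPSCl, imidazole, DMF, rt
Reagents that add atoms: chlorotriisopropylsilane, CC(C)[Si](Cl)(C(C)C)C(C)C
Why: Standard O-silylation gives a bulky, non-directing ether that tolerates butyllithium and shields its own ortho positions.

Step 3
Reactants: 3 [3,5-bis(methoxymethoxy)phenoxy]triisopropylsilane; 4 prenyl bromide
Product: 6 [3,5-bis(methoxymethoxy)-4-(3-methylbut-2-enyl)phenoxy]triisopropylsilane, via C4 aryllithium 5 (not isolated)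
Conditions: n-BuLi, THF, 0 °C; CuI (10 mol%), then 4, –78 °C → rt
Reagents that add atoms: none
Why: Directed ortho-metalation takes place at the carbon flanked by both MOM ethers (double chelation, silyl ether blocking the other sites), and copper-catalysed allylic substitution on prenyl bromide should give the linear SN2 product.

Step 4
Reactants: 6 [3,5-bis(methoxymethoxy)-4-(3-methylbut-2-enyl)phenoxy]triisopropylsilane
Product: 7 3,5-bis(methoxymethoxy)-4-(3-methylbut-2-enyl)phenol
Conditions: tetrabutylammonium fluoride, THF, 0 °C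
Reagents that add atoms: none
Why: Fluoride desilylation of an aryl silyl ether is fast at 0 °C and leaves MOM ethers and the alkene untouched.

Step 5
Reactants: 7 3,5-bis(methoxymethoxy)-4-(3-methylbut-2-enyl)phenol
Product: 8 2-bromo-3,5-bis(methoxymethoxy)-4-(3-methylbut-2-enyl)phenol
Conditions: NBS (1.0 equiv), i-Pr2NH (10 mol%), CH2Cl2, –78 → 0 °C
Reagents that add atoms: N-bromosuccinimide, O=C1CCC(=O)N1Br
Why: Amine-mediated electrophilic aromatic bromination of the very electron-rich phenol goes ortho to the hydroxyl (the two ortho sites are equivalent, the para site is blocked) much faster than NBS attacks the isolated alkene, and one equivalent at low temperature limits dibromination.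

Step 6
Reactants: 8 2-bromo-3,5-bis(methoxymethoxy)-4-(3-methylbut-2-enyl)phenol
Product: 11 3,5-bis(methoxymethoxy)-4-(3-methylbut-2-enyl)-2-(trimethylsilyl)phenyl trifluoromethanesulfonate, via aryl trimethylsilyl ether 9 (not isolated), via lithium 2-silylphenoxide 10 (not isolated)
Conditions: HMDS, THF, 65 °C, evaporate; n-BuLi, THF, –78 °C; Tf2O, –78 °C → rt
Reagents that add atoms: hexamethyldisilazane, C[Si](C)(C)N[Si](C)(C)C; trifluoromethanesulfonic anhydride, O=S(=O)(OS(=O)(=O)C(F)(F)F)C(F)(F)F
Why: O-silylation, then bromine–lithium exchange triggers a 1,3 O-to-C silyl shift (retro-Brook rearrangement) and the resulting phenoxide is triflated, the standard entry to ortho-silylaryl triflates.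

Step 7
Reactants: 12 (S)-4-benzyl-3-propionyloxazolidin-2-one; 13 acetaldehyde
Product: 16 (S)-4-benzyl-3-[(2S,3R)-3-hydroxy-2-methylbutanoyl]oxazolidin-2-one, via Z-boron enolate 14 (not isolated), via boron aldolate 15 (not isolated)
Conditions: n-Bu2BOTf, i-Pr2NEt, CH2Cl2, 0 °C; 13, –78 → 0 °C; H2O2, pH 7 buffer, MeOH
Reagents that add atoms: none
Why: Evans syn-aldol reaction, in which the Z-boron enolate reacts through a chair Zimmerman–Traxler transition state on the face away from the benzyl group and so sets the 2S and 3R centres.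

Step 8
Reactants: 16 (S)-4-benzyl-3-[(2S,3R)-3-hydroxy-2-methylbutanoyl]oxazolidin-2-one
Product: 17 (S)-4-benzyl-3-[(2S,3R)-2-methyl-3-(triisopropylsilyloxy)butanoyl]oxazolidin-2-one
Conditions: TIPSOTf, 2,6-lutidine, CH2Cl2, 0 °C
Reagents that add atoms: triisopropylsilyl trifluoromethanesulfonate, CC(C)[Si](OS(=O)(=O)C(F)(F)F)(C(C)C)C(C)C
Why: O-silylation with a silyl triflate and a hindered pyridine base protects the secondary alcohol without retro-aldol cleavage or epimerisation.

Step 9
Reactants: 17 (S)-4-benzyl-3-[(2S,3R)-2-methyl-3-(triisopropylsilyloxy)butanoyl]oxazolidin-2-one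
Product: 19 (2S,3R)-2-methyl-3-(triisopropylsilyloxy)butanoic acid, via peroxy acid 18 (not isolated)
Conditions: LiOH, H2O2, THF–H2O, 0 °C; Na2SO3; HCl to pH 3
Reagents that add atoms: hydrogen peroxide, OO
Why: Hydroperoxide-mediated imide hydrolysis attacks the exocyclic carbonyl selectively and releases the acid without touching the alpha centre, and the auxiliary is recovered.

Step 10
Reactants: 11 3,5-bis(methoxymethoxy)-4-(3-methylbut-2-enyl)-2-(trimethylsilyl)phenyl trifluoromethanesulfonate; 19 (2S,3R)-2-methyl-3-(triisopropylsilyloxy)butanoic acid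
Product: 21 (2S,3R)-1-[6-hydroxy-2,4-bis(methoxymethoxy)-3-(3-methylbut-2-enyl)phenyl]-2-methyl-3-(triisopropylsilyloxy)butan-1-one, via aryne 20 (not isolated)
Conditions: 11 (1.3 equiv), 19 (1.0 equiv), CsF (4 equiv), THF, 125 °C, sealed tube
Reagents that add atoms: none
Why: Fluoride removes the trimethylsilyl group with loss of triflate to give the aryne across C4a–C8a; the cesium carboxylate adds through oxygen, and the aryl anion so formed attacks the ester carbonyl just created, the four-membered adduct collapsing to the ketone and the O1 phenoxide. The closest known reaction type is the insertion of arynes from ortho-silylaryl triflates into the C–O bond of carboxylic acids to give ortho-hydroxyaryl ketones. No ring closes and no stereocentre is made; the 3R silyloxy carbon (future C2) is remote from the reacting atoms, and the alpha carbon (future C3) can later be equilibrated to the stable trans arrangement. The selectivity needed is regiochemical: the MOM ether beside one aryne carbon (the future C5 oxygen) polarises and distorts the aryne so that the carboxylate bonds to the distal, less hindered carbon next to C8–H (C8a), leaving the anion ortho to oxygen where it is inductively stabilised, so the acyl group lands on C4a. The high temperature favours acyl transfer over protonation of the aryl anion, which would stop at the aryl ester. The triisopropylsilyl ether resists CsF in THF, and the MOM ethers keep O5 and O7 masked, so only O1 is free afterwards.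

Step 11
Reactants: 21 (2S,3R)-1-[6-hydroxy-2,4-bis(methoxymethoxy)-3-(3-methylbut-2-enyl)phenyl]-2-methyl-3-(triisopropylsilyloxy)butan-1-one
Product: 22 (2S,3R)-3-hydroxy-1-[6-hydroxy-2,4-bis(methoxymethoxy)-3-(3-methylbut-2-enyl)phenyl]-2-methylbutan-1-one
Conditions: HF·pyridine, pyridine, THF, 0 °C → rt
Reagents that add atoms: none
Why: Buffered fluoride desilylation under mildly acidic conditions removes the secondary silyl ether while avoiding retro-aldol cleavage or beta-elimination and leaving the aryl MOM ethers intact.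

Step 12
Reactants: 22 (2S,3R)-3-hydroxy-1-[6-hydroxy-2,4-bis(methoxymethoxy)-3-(3-methylbut-2-enyl)phenyl]-2-methylbutan-1-one
Product: 23 (2S,3S)-5,7-bis(methoxymethoxy)-2,3-dimethyl-6-(3-methylbut-2-enyl)chroman-4-one
Conditions: PPh3, DIAD, THF, 0 °C → rt
Reagents that add atoms: none
Why: Intramolecular Mitsunobu etherification, in which the chelated ortho-acyl phenol (the only free phenol) displaces the oxyphosphonium with inversion (6-exo-tet), turning the 3R carbinol into C2 (S) and giving the trans-2,3-dimethylchromanone.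

Step 13
Reactants: 23 (2S,3S)-5,7-bis(methoxymethoxy)-2,3-dimethyl-6-(3-methylbut-2-enyl)chroman-4-one
Product: 24 (2S,3S)-5,7-dihydroxy-2,3-dimethyl-6-(3-methylbut-2-enyl)chroman-4-one
Conditions: HCl (3 M), MeOH, rt → 40 °C
Reagents that add atoms: none
Why: Acid-catalysed acetal exchange with methanol removes both MOM ethers under conditions that ortho-prenylphenols normally tolerate, and any enolisation at C3 returns the favoured trans isomer.

Step 14
Reactants: 24 (2S,3S)-5,7-dihydroxy-2,3-dimethyl-6-(3-methylbut-2-enyl)chroman-4-one; 25 hex-2-ynal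
Product: 27 methyl (3R)-3-[(2S,3S)-5,7-dihydroxy-2,3-dimethyl-6-(3-methylbut-2-enyl)-4-oxochroman-8-yl]hexanoate, via tricyclic lactone 26 (not isolated)
Conditions: (5aS,10bR)-2-mesityl-5a,10b-dihydro-4H,6H-indeno[2,1-b][1,2,4]triazolo[4,3-d][1,4]oxazin-2-ium chloride (10 mol%), toluene, 40 °C; then MeOH, DMAP (20 mol%), rt
Reagents that add atoms: methanol, CO
Why: Chiral-carbene redox annulation, in which the ynal becomes an alpha,beta-unsaturated acyl azolium, O7 adds and a Coates–Claisen-type rearrangement forms the C8–C bond on the face set by the aminoindanol catalyst (R centre), lactonisation on O7 releases the carbene, and transesterification with methanol opens the activated aryl lactone; C8 is the only unsubstituted ring carbon and O7 the only hydroxyl next to it, so the regiochemistry is fixed.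

Compound list
1 | phloroglucinol (benzene-1,3,5-triol) | Oc1cc(O)cc(O)c1 | starting material
2 | 3,5-bis(methoxymethoxy)phenol | COCOc1cc(O)cc(OCOC)c1 | intermediate
3 | [3,5-bis(methoxymethoxy)phenoxy]triisopropylsilane | COCOc1cc(OCOC)cc(O[Si](C(C)C)(C(C)C)C(C)C)c1 | intermediate
4 | prenyl bromide (1-bromo-3-methylbut-2-ene) | CC(C)=CCBr | starting material
5 | [2,6-bis(methoxymethoxy)-4-(triisopropylsilyloxy)phenyl]lithium | [Li]c1c(OCOC)cc(O[Si](C(C)C)(C(C)C)C(C)C)cc1OCOC | intermediate
6 | [3,5-bis(methoxymethoxy)-4-(3-methylbut-2-enyl)phenoxy]triisopropylsilane | COCOc1cc(O[Si](C(C)C)(C(C)C)C(C)C)cc(OCOC)c1CC=C(C)C | intermediate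
7 | 3,5-bis(methoxymethoxy)-4-(3-methylbut-2-enyl)phenol | COCOc1cc(O)cc(OCOC)c1CC=C(C)C | intermediate
8 | 2-bromo-3,5-bis(methoxymethoxy)-4-(3-methylbut-2-enyl)phenol | COCOc1cc(O)c(Br)c(OCOC)c1CC=C(C)C | intermediate
9 | [2-bromo-3,5-bis(methoxymethoxy)-4-(3-methylbut-2-enyl)phenoxy]trimethylsilane | COCOc1cc(O[Si](C)(C)C)c(Br)c(OCOC)c1CC=C(C)C | intermediate
10 | lithium 3,5-bis(methoxymethoxy)-4-(3-methylbut-2-enyl)-2-(trimethylsilyl)phenoxide | [Li+].[O-]c1cc(OCOC)c(CC=C(C)C)c(OCOC)c1[Si](C)(C)C | intermediate
11 | 3,5-bis(methoxymethoxy)-4-(3-methylbut-2-enyl)-2-(trimethylsilyl)phenyl trifluoromethanesulfonate | FC(F)(F)S(=O)(=O)Oc1cc(OCOC)c(CC=C(C)C)c(OCOC)c1[Si](C)(C)C | intermediate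
12 | (S)-4-benzyl-3-propionyloxazolidin-2-one | CCC(=O)N1[C@@H](Cc2ccccc2)COC1=O | starting material
13 | acetaldehyde | CC=O | starting material
14 | (S)-4-benzyl-3-[(Z)-1-(dibutylboryloxy)prop-1-enyl]oxazolidin-2-one | CCCCB(CCCC)O/C(=C\C)N1[C@@H](Cc2ccccc2)COC1=O | intermediate
15 | (S)-4-benzyl-3-[(2S,3R)-3-(dibutylboryloxy)-2-methylbutanoyl]oxazolidin-2-one | CCCCB(CCCC)O[C@H](C)[C@H](C)C(=O)N1[C@@H](Cc2ccccc2)COC1=O | intermediate
16 | (S)-4-benzyl-3-[(2S,3R)-3-hydroxy-2-methylbutanoyl]oxazolidin-2-one | O[C@H](C)[C@H](C)C(=O)N1[C@@H](Cc2ccccc2)COC1=O | intermediate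
17 | (S)-4-benzyl-3-[(2S,3R)-2-methyl-3-(triisopropylsilyloxy)butanoyl]oxazolidin-2-one | CC(C)[Si](C(C)C)(C(C)C)O[C@H](C)[C@H](C)C(=O)N1[C@@H](Cc2ccccc2)COC1=O | intermediate
18 | (2S,3R)-2-methyl-3-(triisopropylsilyloxy)butaneperoxoic acid | CC(C)[Si](C(C)C)(C(C)C)O[C@H](C)[C@H](C)C(=O)OO | intermediate
19 | (2S,3R)-2-methyl-3-(triisopropylsilyloxy)butanoic acid | CC(C)[Si](C(C)C)(C(C)C)O[C@H](C)[C@H](C)C(=O)O | intermediate
20 | 1,2-didehydro-3,5-bis(methoxymethoxy)-4-(3-methylbut-2-enyl)benzene (aryne) | C1#CC(OCOC)=C(CC=C(C)C)C(OCOC)=C1 | intermediate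
21 | (2S,3R)-1-[6-hydroxy-2,4-bis(methoxymethoxy)-3-(3-methylbut-2-enyl)phenyl]-2-methyl-3-(triisopropylsilyloxy)butan-1-one | CC(C)[Si](C(C)C)(C(C)C)O[C@H](C)[C@H](C)C(=O)c1c(O)cc(OCOC)c(CC=C(C)C)c1OCOC | intermediate
22 | (2S,3R)-3-hydroxy-1-[6-hydroxy-2,4-bis(methoxymethoxy)-3-(3-methylbut-2-enyl)phenyl]-2-methylbutan-1-one | O[C@H](C)[C@H](C)C(=O)c1c(O)cc(OCOC)c(CC=C(C)C)c1OCOC | intermediate
23 | (2S,3S)-5,7-bis(methoxymethoxy)-2,3-dimethyl-6-(3-methylbut-2-enyl)chroman-4-one | COCOc1cc2O[C@@H](C)[C@H](C)C(=O)c2c(OCOC)c1CC=C(C)C | intermediate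
24 | (2S,3S)-5,7-dihydroxy-2,3-dimethyl-6-(3-methylbut-2-enyl)chroman-4-one | Oc1cc2O[C@@H](C)[C@H](C)C(=O)c2c(O)c1CC=C(C)C | intermediate
25 | hex-2-ynal | CCCC#CC=O | starting material
26 | (2S,3S,10R)-5-hydroxy-2,3-dimethyl-6-(3-methylbut-2-enyl)-10-propyl-2,3,9,10-tetrahydro-4H,8H-pyrano[2,3-f]chromene-4,8-dione | CCC[C@@H]1CC(=O)Oc2c1c1O[C@@H](C)[C@H](C)C(=O)c1c(O)c2CC=C(C)C | intermediate
27 | methyl (3R)-3-[(2S,3S)-5,7-dihydroxy-2,3-dimethyl-6-(3-methylbut-2-enyl)-4-oxochroman-8-yl]hexanoate | CCC[C@H](CC(=O)OC)c1c(O)c(CC=C(C)C)c(O)c2c1O[C@@H](C)[C@H](C)C2=O | target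

Total step count: 14.
Longest linear sequence: 11 steps (steps 1–6 and 10–14); the acid branch (steps 7–9) joins at step 10.

Steps most likely to fail

Step 10 (aryne insertion). The aryl anion may be protonated before it reaches the ester carbonyl, so that the sequence stops at the O-aryl ester, or the silyloxy group may be lost by beta-elimination at 125 °C. The fallback replaces the aryne by an anionic Fries rearrangement and sets out from bromophenol 8 and acid 19. Steglich esterification (DCC, DMAP, CH2Cl2, 0 °C → rt) should give the bromoaryl ester F1. Treatment with t-BuLi (2 equiv, THF, –100 → –78 °C) should then effect bromine–lithium exchange, and the ortho-lithiated ester should undergo 1,3 O-to-C acyl migration. This forms the same C4a–C4 bond and frees the same O1, with the regiochemistry fixed by the position of the bromine. Aqueous work-up rejoins the route at ketone 21.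

Step 14 (carbene annulation). Facial selectivity at the new benzylic centre may be poor, or the acyl azolium may acylate a phenol oxygen without C–C bond formation. The fallback uses iminium catalysis and sets out from 24. Friedel–Crafts conjugate addition of C8 to (E)-hex-2-enal, catalysed by (S)-alpha,alpha-diphenylprolinol trimethylsilyl ether (20 mol%, PhCO2H, toluene, 0 °C; antipode confirmed in the same kind of trial), with closure of the aldehyde on O7, should give the lactol F2. Oxidation of the lactol with Ag2CO3 on Celite (toluene, reflux) should give lactone 26, which is methanolysed as in step 14 to reach 27.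

Step 12 (Mitsunobu closure). Dehydration of the beta-hydroxy ketone may compete with displacement, and unselective oxa-Michael closure of the resulting enone would erode the configuration at C2. The fallback uses an asymmetric oxa-Michael closure and sets out from 22. Deliberate dehydration with methyl N-(triethylammoniosulfonyl)carbamate (Burgess reagent, THF, 50 °C) should give the tigloyl phenol F3. Quinidine (10 mol%, chlorobenzene, rt) should then catalyse enantioselective intramolecular oxa-Michael addition of O1, which sets C2 and gives mainly the cis chromanone F4. Et3N (CH2Cl2, rt) epimerises C3 of that product, so the route is rejoined at the trans chromanone 23.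

Further compounds
F1 | step 10 | 2-bromo-3,5-bis(methoxymethoxy)-4-(3-methylbut-2-enyl)phenyl (2S,3R)-2-methyl-3-(triisopropylsilyloxy)butanoate | CC(C)[Si](C(C)C)(C(C)C)O[C@H](C)[C@H](C)C(=O)Oc1cc(OCOC)c(CC=C(C)C)c(OCOC)c1Br
F2 | step 14 | (2S,3S,10R)-5,8-dihydroxy-2,3-dimethyl-6-(3-methylbut-2-enyl)-10-propyl-2,3,9,10-tetrahydro-4H,8H-pyrano[2,3-f]chromen-4-one (both C8 anomers) | CCC[C@@H]1CC(O)Oc2c1c1O[C@@H](C)[C@H](C)C(=O)c1c(O)c2CC=C(C)C
F3 | step 12 | (E)-1-[6-hydroxy-2,4-bis(methoxymethoxy)-3-(3-methylbut-2-enyl)phenyl]-2-methylbut-2-en-1-one | C/C=C(\C)C(=O)c1c(O)cc(OCOC)c(CC=C(C)C)c1OCOC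
F4 | step 12 | (2S,3R)-5,7-bis(methoxymethoxy)-2,3-dimethyl-6-(3-methylbut-2-enyl)chroman-4-one | COCOc1cc2O[C@@H](C)[C@@H](C)C(=O)c2c(OCOC)c1CC=C(C)C
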